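**Retrosynthetic overview**

1. Target 17 comes from 16 by hydrogenolysis of five benzyl ethers; 16 comes from bichalcone 15 by a double catalyst-controlled oxa-Michael closure that forms both pyranone rings last and sets C2 and C2''.
2. 15 comes from two Claisen–Schmidt condensations on a biaryl core: the acetyl group (future C3''/C4'') with aldehyde 9, and the ring B aldehyde (future C2) with acetophenone 14.
3. Feature on which the strategy rests: the hindered C3'–C8'' biaryl bond between ring B of the 5,7-dihydroxyflavanone unit and ring A of the 7-methoxyflavanone unit, flanked by O4' and by the oxygen on C8a'' (future O1''), with C8'' to be taken in preference to C6''.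
4. Biaryl 8 comes from 7 by palladium-catalysed intramolecular C–H arylation across an O4'–CH2–O(C8a'') formaldehyde acetal bridge, closing a temporary seven-membered dioxepine; 7 comes from phenol 2 and chloromethyl ether 6 (made from 3).
5. Ring order: temporary dioxepine closed (step 5) and opened (step 7), then the two pyranone rings together (step 11).

Key step: step 5

Assumption: no configuration is given for the C3'–C8'' axis, so the biaryl is treated as a freely equilibrating set of rotamers; only C2 and C2'' (both S) are controlled.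
Assumption: the quinine-derived thiourea of step 11 is taken to favour the (2S) sense; this is to be checked on 2'-hydroxy-4',6'-bis(benzyloxy)chalcone, and the quinidine-derived pseudoenantiomer is used if the sense is opposite.

**Route**

Step 1
Reactants: 1 2',6'-dihydroxy-4'-methoxyacetophenone
Product: 2 1-[2-(benzyloxy)-6-hydroxy-4-methoxyphenyl]ethan-1-one
Conditions: BnBr (1.05 equiv), K2CO3, acetone, reflux
Reagents that add atoms: benzyl bromide, BrCc1ccccc1
Why: Williamson ether synthesis; the two hydroxyls of 1 are equivalent, and once one is benzylated the other is locked in the hydrogen bond to the acetyl carbonyl and reacts far more slowly, so one equivalent of BnBr should stop at the mono-ether.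

Step 2
Reactants: 3 4-hydroxy-3-iodobenzaldehyde
Product: 4 3-iodo-4-[(methylsulfanyl)methoxy]benzaldehyde
Conditions: NaH, ClCH2SMe, NaI (cat.), DMF, 0 °C to rt
Reagents that add atoms: chloromethyl methyl sulfide, CSCCl
Why: Williamson-type O-alkylation of the acidic para-formyl phenoxide gives the methylthiomethyl (O,S-acetal) ether, the latent form of the bridging carbon; it is made before the aldehyde is masked because an acetal of the free para-hydroxybenzaldehyde would be too labile to handle.

Step 3
Reactants: 4 3-iodo-4-[(methylsulfanyl)methoxy]benzaldehyde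
Product: 5 2-{3-iodo-4-[(methylsulfanyl)methoxy]phenyl}-1,3-dioxolane
Conditions: HOCH2CH2OH, PPTS (cat.), toluene, reflux, azeotropic removal of water
Reagents that add atoms: ethylene glycol, OCCO
Why: Acid-catalysed acetalisation with removal of water masks the aldehyde as the base-stable 1,3-dioxolane under catalysis mild enough to leave the aryl O,S-acetal intact.

Step 4
Reactants: 5 2-{3-iodo-4-[(methylsulfanyl)methoxy]phenyl}-1,3-dioxolane; 2 1-[2-(benzyloxy)-6-hydroxy-4-methoxyphenyl]ethan-1-one
Product: 7 1-[2-(benzyloxy)-6-{[4-(1,3-dioxolan-2-yl)-2-iodophenoxy]methoxy}-4-methoxyphenyl]ethan-1-one, via aryl chloromethyl ether 6 (not isolated)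
Conditions: SO2Cl2, CH2Cl2, 0 °C, then evaporation; 2, NaH, DMF–THF, 0 °C to rt
Reagents that add atoms: none
Why: Sulfuryl chloride converts the O,S-acetal through its chlorosulfonium salt into chloromethyl ether 6 (its ring is deactivated by iodine and so escapes chlorination and sulfenylation, unlike the phloroglucinol ring of 2), and Williamson alkylation of the sodium phenoxide of 2 by this α-chloro ether, as in MOM protection of chelated phenols, gives the mixed diaryl formaldehyde acetal.

Step 5
Reactants: 7 1-[2-(benzyloxy)-6-{[4-(1,3-dioxolan-2-yl)-2-iodophenoxy]methoxy}-4-methoxyphenyl]ethan-1-one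
Product: 8 1-[3-(benzyloxy)-10-(1,3-dioxolan-2-yl)-1-methoxydibenzo[d,f][1,3]dioxepin-4-yl]ethan-1-one
Conditions: Pd(OAc)2 (10 mol %), PCy3·HBF4 (20 mol %), PivOH (30 mol %), K2CO3 (2 equiv), Ag2CO3 (0.5 equiv), degassed DMA, 110 °C
Reagents that add atoms: none
Why: Zerovalent palladium, formed from Pd(OAc)2 and PCy3, inserts into the C3'–I bond of 7, Ag2CO3 strips the inhibiting iodide, and the pivalate-bound divalent palladium aryl cleaves the C8''–H bond by concerted metalation–deprotonation before C–C reductive elimination from the eight-membered palladacycle gives the C3'–C8'' bond. The closest known reaction type is the palladium-catalysed intramolecular direct arylation of tethered aryl halides under phosphine/pivalate conditions, which closes six- and seven-membered biaryl rings, including rings bridged through two aryloxy oxygens. The single ring formed, the dibenzo[d,f][1,3]dioxepine, is closed by this intramolecular C–H arylation as a seven-membered ring through contraction of the palladacycle. No stereocentre is created; the bridged biaryl is only conformationally twisted and the bridge is removed in step 7. The step needs site selectivity for C8'' over C6'' and C–H arylation in preference to reduction of the C–I bond: the one-carbon bridge hangs from the oxygen on C8a'', whose other ortho carbon C4a'' carries the acetyl group, so C8''–H is the only C–H bond within reach (C6'' would demand a para-bridged ring), and it is acidified by its two flanking oxygen substituents. K2CO3 is too weak to enolise the hindered acetyl group, and both acetals are inert to the basic medium.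

Step 6
Reactants: 8 1-[3-(benzyloxy)-10-(1,3-dioxolan-2-yl)-1-methoxydibenzo[d,f][1,3]dioxepin-4-yl]ethan-1-one; 9 4-(benzyloxy)benzaldehyde
Product: 10 (E)-1-[3-(benzyloxy)-10-(1,3-dioxolan-2-yl)-1-methoxydibenzo[d,f][1,3]dioxepin-4-yl]-3-[4-(benzyloxy)phenyl]prop-2-en-1-one
Conditions: KOH (aq. 50 %), EtOH–THF, rt
Reagents that add atoms: none
Why: Claisen–Schmidt (crossed aldol) condensation of the only enolisable ketone with the non-enolisable aldehyde 9 gives the thermodynamically favoured E-enone, while the ring B aldehyde stays masked and both acetals are stable to hydroxide.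

Step 7
Reactants: 10 (E)-1-[3-(benzyloxy)-10-(1,3-dioxolan-2-yl)-1-methoxydibenzo[d,f][1,3]dioxepin-4-yl]-3-[4-(benzyloxy)phenyl]prop-2-en-1-one
Product: 11 3-{4-(benzyloxy)-3-[(E)-3-(4-(benzyloxy)phenyl)prop-2-enoyl]-2-hydroxy-6-methoxyphenyl}-4-hydroxybenzaldehyde
Conditions: conc. aq. HCl, MeOH–THF, 55 °C; then H2O, rt
Reagents that add atoms: water, O
Why: Acid-catalysed transacetalisation: in methanol the seven-membered diaryl acetal opens to an aryl methoxymethyl ether that is cleaved in turn, the bridging carbon leaving as volatile dimethoxymethane instead of alkylating the electron-rich ring, and the dioxolane is hydrolysed on dilution with water, while aryl benzyl ethers and the enone should tolerate methanolic HCl at this temperature.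

Step 8
Reactants: 11 3-{4-(benzyloxy)-3-[(E)-3-(4-(benzyloxy)phenyl)prop-2-enoyl]-2-hydroxy-6-methoxyphenyl}-4-hydroxybenzaldehyde
Product: 12 4-(benzyloxy)-3-{4-(benzyloxy)-3-[(E)-3-(4-(benzyloxy)phenyl)prop-2-enoyl]-2-hydroxy-6-methoxyphenyl}benzaldehyde
Conditions: BnBr (1.05 equiv), K2CO3 (1.1 equiv), DMF, rt
Reagents that add atoms: benzyl bromide, BrCc1ccccc1
Why: Williamson etherification with one equivalent of weak base is selective for the far more acidic, unchelated para-formyl phenol O4'–H (the hydroxyl next to the enone carbonyl is hydrogen-bonded and flanked by the aryl group), and the benzyl ether keeps a phenoxide from deactivating the aldehyde in step 10.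

Step 9
Reactants: 13 2',4',6'-trihydroxyacetophenone
Product: 14 1-[2,4-bis(benzyloxy)-6-hydroxyphenyl]ethan-1-one
Conditions: BnBr (2.1 equiv), K2CO3, DMF, 0 °C to rt
Reagents that add atoms: benzyl bromide, BrCc1ccccc1
Why: Williamson etherification of the two more reactive hydroxyls, the third being protected by its hydrogen bond to the acetyl carbonyl once one ortho oxygen is benzylated.

Step 10
Reactants: 12 4-(benzyloxy)-3-{4-(benzyloxy)-3-[(E)-3-(4-(benzyloxy)phenyl)prop-2-enoyl]-2-hydroxy-6-methoxyphenyl}benzaldehyde; 14 1-[2,4-bis(benzyloxy)-6-hydroxyphenyl]ethan-1-one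
Product: 15 (E)-1-[2,4-bis(benzyloxy)-6-hydroxyphenyl]-3-{4-(benzyloxy)-3-[4-(benzyloxy)-3-{(E)-3-[4-(benzyloxy)phenyl]prop-2-enoyl}-2-hydroxy-6-methoxyphenyl]phenyl}prop-2-en-1-one (bichalcone)
Conditions: KOH (aq. 50 %), EtOH–THF, rt; then cold 1 M HCl
Reagents that add atoms: none
Why: Claisen–Schmidt condensation in which 14 is the only enolisable partner, the existing enone has no α-hydrogen and sits as its unreactive phenoxide, and hydroxide reopens any flavanone formed from 11 or 12 in steps 7 and 8, so both enones should arrive in the open E form.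

Step 11
Reactants: 15 bichalcone
Product: 16 (2S)-5,7-bis(benzyloxy)-2-{4-(benzyloxy)-3-[(2S)-5-(benzyloxy)-2-[4-(benzyloxy)phenyl]-7-methoxy-4-oxochroman-8-yl]phenyl}chroman-4-one
Conditions: quinine-derived thiourea N-[3,5-bis(trifluoromethyl)phenyl]-N'-[(8S,9S)-6'-methoxycinchonan-9-yl]thiourea (20 mol %), toluene–CH2Cl2, 0 °C to rt
Reagents that add atoms: none
Why: Organocatalytic asymmetric intramolecular oxa-Michael addition of 2'-hydroxychalcones: the quinuclidine nitrogen takes up the phenol proton while the thiourea binds the enone carbonyl, so each phenol oxygen adds 6-endo-trig to one face of its β-carbon and C2 and C2'' are both set by the catalyst in two independent events, the minor sense of either event ending mainly in the (2R,2''S) and (2S,2''R) diastereomers, which chromatography should remove.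

Step 12
Reactants: 16 pentabenzyl (2S,2''S)-biflavanone
Product: 17 (2S)-8-{5-[(2S)-5,7-dihydroxy-4-oxochroman-2-yl]-2-hydroxyphenyl}-5-hydroxy-2-(4-hydroxyphenyl)-7-methoxychroman-4-one
Conditions: H2 (1 atm), 10 % Pd/C, EtOAc–MeOH, rt
Reagents that add atoms: none
Why: Catalytic hydrogenolysis of the five aryl benzyl ethers under neutral conditions should leave the base-sensitive C2 and C2'' stereocentres untouched, provided it is stopped at full debenzylation before the benzylic C2–O1 bonds are opened reductively.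

**Compound list**

1 | 2',6'-dihydroxy-4'-methoxyacetophenone | COc1cc(O)c(C(C)=O)c(O)c1 | starting material
2 | 1-[2-(benzyloxy)-6-hydroxy-4-methoxyphenyl]ethan-1-one | COc1cc(O)c(C(C)=O)c(OCc2ccccc2)c1 | intermediate
3 | 4-hydroxy-3-iodobenzaldehyde | O=Cc1ccc(O)c(I)c1 | starting material
4 | 3-iodo-4-[(methylsulfanyl)methoxy]benzaldehyde | CSCOc1ccc(C=O)cc1I | intermediate
5 | 2-{3-iodo-4-[(methylsulfanyl)methoxy]phenyl}-1,3-dioxolane | CSCOc1ccc(C2OCCO2)cc1I | intermediate
6 | 2-[4-(chloromethoxy)-3-iodophenyl]-1,3-dioxolane | ClCOc1ccc(C2OCCO2)cc1I | intermediate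
7 | 1-[2-(benzyloxy)-6-{[4-(1,3-dioxolan-2-yl)-2-iodophenoxy]methoxy}-4-methoxyphenyl]ethan-1-one | COc1cc(OCc2ccccc2)c(C(C)=O)c(OCOc2ccc(C3OCCO3)cc2I)c1 | intermediate
8 | 1-[3-(benzyloxy)-10-(1,3-dioxolan-2-yl)-1-methoxydibenzo[d,f][1,3]dioxepin-4-yl]ethan-1-one | COc1cc(OCc2ccccc2)c(C(C)=O)c2OCOc3ccc(C4OCCO4)cc3-c12 | intermediate
9 | 4-(benzyloxy)benzaldehyde | O=Cc1ccc(OCc2ccccc2)cc1 | starting material
10 | (E)-1-[3-(benzyloxy)-10-(1,3-dioxolan-2-yl)-1-methoxydibenzo[d,f][1,3]dioxepin-4-yl]-3-[4-(benzyloxy)phenyl]prop-2-en-1-one | COc1cc(OCc2ccccc2)c(C(=O)/C=C/c2ccc(OCc3ccccc3)cc2)c2OCOc3ccc(C4OCCO4)cc3-c12 | intermediate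
11 | 3-{4-(benzyloxy)-3-[(E)-3-(4-(benzyloxy)phenyl)prop-2-enoyl]-2-hydroxy-6-methoxyphenyl}-4-hydroxybenzaldehyde | COc1cc(OCc2ccccc2)c(C(=O)/C=C/c2ccc(OCc3ccccc3)cc2)c(O)c1-c1cc(C=O)ccc1O | intermediate
12 | 4-(benzyloxy)-3-{4-(benzyloxy)-3-[(E)-3-(4-(benzyloxy)phenyl)prop-2-enoyl]-2-hydroxy-6-methoxyphenyl}benzaldehyde | COc1cc(OCc2ccccc2)c(C(=O)/C=C/c2ccc(OCc3ccccc3)cc2)c(O)c1-c1cc(C=O)ccc1OCc1ccccc1 | intermediate
13 | 2',4',6'-trihydroxyacetophenone | CC(=O)c1c(O)cc(O)cc1O | starting material
14 | 1-[2,4-bis(benzyloxy)-6-hydroxyphenyl]ethan-1-one | CC(=O)c1c(O)cc(OCc2ccccc2)cc1OCc1ccccc1 | intermediate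
15 | (E)-1-[2,4-bis(benzyloxy)-6-hydroxyphenyl]-3-{4-(benzyloxy)-3-[4-(benzyloxy)-3-{(E)-3-[4-(benzyloxy)phenyl]prop-2-enoyl}-2-hydroxy-6-methoxyphenyl]phenyl}prop-2-en-1-one | COc1cc(OCc2ccccc2)c(C(=O)/C=C/c2ccc(OCc3ccccc3)cc2)c(O)c1-c1cc(/C=C/C(=O)c2c(O)cc(OCc3ccccc3)cc2OCc2ccccc2)ccc1OCc1ccccc1 | intermediate
16 | (2S)-5,7-bis(benzyloxy)-2-{4-(benzyloxy)-3-[(2S)-5-(benzyloxy)-2-[4-(benzyloxy)phenyl]-7-methoxy-4-oxochroman-8-yl]phenyl}chroman-4-one | COc1cc(OCc2ccccc2)c2c(c1-c1cc([C@@H]3CC(=O)c4c(OCc5ccccc5)cc(OCc5ccccc5)cc4O3)ccc1OCc1ccccc1)O[C@H](c1ccc(OCc3ccccc3)cc1)CC2=O | intermediate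
17 | (2S)-8-{5-[(2S)-5,7-dihydroxy-4-oxochroman-2-yl]-2-hydroxyphenyl}-5-hydroxy-2-(4-hydroxyphenyl)-7-methoxychroman-4-one (CNP0237714.1) | COc1cc(O)c2c(c1-c1cc([C@@H]3CC(=O)c4c(O)cc(O)cc4O3)ccc1O)O[C@H](c1ccc(O)cc1)CC2=O | target

**Count**

Total steps: 12. Longest linear sequence: 10 steps (from 3 through steps 2 to 8 and 10 to 12).

**Steps most likely to fail**

Step 5 (key step). C–H metalation at the electron-rich C8'' position, which has two ortho substituents, may be slow. Reduction of the C–I bond, intermolecular coupling or iodide inhibition of the catalyst could then take over. The fallback forms the C3'–C8'' bond intermolecularly and sets out from 2 (with 3 and 9).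
- Iodination of 2 with N-iodosuccinimide (MeCN, cat. TFA, 0 °C), directed ortho to the free chelated hydroxyl, should give 1-[6-(benzyloxy)-2-hydroxy-3-iodo-4-methoxyphenyl]ethan-1-one F1; the position of iodine is to be confirmed by HMBC.
- Claisen–Schmidt condensation of F1 with 9 (KOH, EtOH–THF) should give (E)-1-[6-(benzyloxy)-2-hydroxy-3-iodo-4-methoxyphenyl]-3-[4-(benzyloxy)phenyl]prop-2-en-1-one F2.
- In parallel, 3 is benzylated (BnBr, K2CO3, DMF) to 4-(benzyloxy)-3-iodobenzaldehyde F3.
- Miyaura borylation of F3 (bis(pinacolato)diboron, PdCl2(dppf), KOAc, dioxane, 80 °C) gives 4-(benzyloxy)-3-(4,4,5,5-tetramethyl-1,3,2-dioxaborolan-2-yl)benzaldehyde F4.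
- Suzuki–Miyaura coupling of F2 with F4 (Pd(OAc)2, SPhos, K3PO4, toluene–H2O, 80 °C) comes back to the route at 12.

Regiocontrol then rests on the phenol-directed iodination instead of the bridge.

Step 11. Facial selectivity may be incomplete in one or both ring closures, or may erode through reversible retro-oxa-Michael opening under the basic catalyst, most likely at the hindered phenol next to the biaryl bond. The fallback replaces asymmetric catalysis by resolution with recycling and sets out from 15. Closure without chiral control (NaOAc, EtOH, reflux) gives the mixture of the four stereoisomers of the pentabenzyl biflavanone F5. The (2S,2''S) isomer is isolated by preparative HPLC on a chiral stationary phase (amylose tris(3,5-dimethylphenylcarbamate)), which comes back to the route at 16. The other isomers are reopened to 15 (KOH, EtOH–THF; then cold acid) and cycled again.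

Step 7. Cleavage of the robust diaryl acetal may be incomplete, or the forcing acid it needs may cause premature ring closure of the freed hydroxy-enone, methanol addition to the enone or loss of the benzyl ether next to the carbonyl. The fallback opens the bridge before any enone exists and sets out from 8.
- HCl in MeOH at reflux (then water) gives 3-[3-acetyl-4-(benzyloxy)-2-hydroxy-6-methoxyphenyl]-4-hydroxybenzaldehyde F6.
- Selective O4'-benzylation (BnBr, K2CO3, DMF) gives 3-[3-acetyl-4-(benzyloxy)-2-hydroxy-6-methoxyphenyl]-4-(benzyloxy)benzaldehyde F7.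
- The aldehyde is masked again (ethylene glycol, PPTS, toluene, reflux) as 1-{6-(benzyloxy)-3-[2-(benzyloxy)-5-(1,3-dioxolan-2-yl)phenyl]-2-hydroxy-4-methoxyphenyl}ethan-1-one F8.
- Claisen–Schmidt condensation with 9 (KOH, EtOH–THF) gives (E)-1-{6-(benzyloxy)-3-[2-(benzyloxy)-5-(1,3-dioxolan-2-yl)phenyl]-2-hydroxy-4-methoxyphenyl}-3-[4-(benzyloxy)phenyl]prop-2-en-1-one F9.
- Mild hydrolysis of the dioxolane (1 M HCl, THF, rt) comes back to the route at 12.

**Further compounds**

F1 | step 5 | 1-[6-(benzyloxy)-2-hydroxy-3-iodo-4-methoxyphenyl]ethan-1-one | COc1cc(OCc2ccccc2)c(C(C)=O)c(O)c1I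
F2 | step 5 | (E)-1-[6-(benzyloxy)-2-hydroxy-3-iodo-4-methoxyphenyl]-3-[4-(benzyloxy)phenyl]prop-2-en-1-one | COc1cc(OCc2ccccc2)c(C(=O)/C=C/c2ccc(OCc3ccccc3)cc2)c(O)c1I
F3 | step 5 | 4-(benzyloxy)-3-iodobenzaldehyde | O=Cc1ccc(OCc2ccccc2)c(I)c1
F4 | step 5 | 4-(benzyloxy)-3-(4,4,5,5-tetramethyl-1,3,2-dioxaborolan-2-yl)benzaldehyde | O=Cc1ccc(OCc2ccccc2)c(B2OC(C)(C)C(C)(C)O2)c1
F5 | step 11 | pentabenzyl biflavanone as the mixture of its four stereoisomers at C2 and C2'' | COc1cc(OCc2ccccc2)c2c(c1-c1cc(C3CC(=O)c4c(OCc5ccccc5)cc(OCc5ccccc5)cc4O3)ccc1OCc1ccccc1)OC(c1ccc(OCc3ccccc3)cc1)CC2=O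
F6 | step 7 | 3-[3-acetyl-4-(benzyloxy)-2-hydroxy-6-methoxyphenyl]-4-hydroxybenzaldehyde | COc1cc(OCc2ccccc2)c(C(C)=O)c(O)c1-c1cc(C=O)ccc1O
F7 | step 7 | 3-[3-acetyl-4-(benzyloxy)-2-hydroxy-6-methoxyphenyl]-4-(benzyloxy)benzaldehyde | COc1cc(OCc2ccccc2)c(C(C)=O)c(O)c1-c1cc(C=O)ccc1OCc1ccccc1
F8 | step 7 | 1-{6-(benzyloxy)-3-[2-(benzyloxy)-5-(1,3-dioxolan-2-yl)phenyl]-2-hydroxy-4-methoxyphenyl}ethan-1-one | COc1cc(OCc2ccccc2)c(C(C)=O)c(O)c1-c1cc(C2OCCO2)ccc1OCc1ccccc1
F9 | step 7 | (E)-1-{6-(benzyloxy)-3-[2-(benzyloxy)-5-(1,3-dioxolan-2-yl)phenyl]-2-hydroxy-4-methoxyphenyl}-3-[4-(benzyloxy)phenyl]prop-2-en-1-one | COc1cc(OCc2ccccc2)c(C(=O)/C=C/c2ccc(OCc3ccccc3)cc2)c(O)c1-c1cc(C2OCCO2)ccc1OCc1ccccc1
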